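**The comparison.** I ask which of two new flasks, noon or midnight, turns more of its reacted monomer into chains rather than side product; noon runs warmer.

| setting | south-east | north-east | noon | midnight |
|---|---|---|---|---|
| free monomer | 0.054 M (fed, over 3.0 h) | 0.054 M (fed, over 3.0 h) | 0.054 M (fed, over 3.0 h) | 0.054 M (fed, over 3.0 h) |
| transfer agent | 0.81 mM | 3.2 mM | 1.62 mM | 1.62 mM |
| initiator | 5.3 mM | 5.3 mM | 5.3 mM | 5.3 mM |
| temperature | 6 °C | 20 °C | 25 °C | 0 °C |
| remark | run made earlier | run made earlier |  |  |
| time |  |  | 3.0 h | 3.0 h |

| run | time / h | monomer in chains / % | side product / % | free monomer / % |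
|---|---|---|---|---|
| south-east | 0.667 | 0.8 | 0.6 | 18.7 |
| south-east | 2.00 | 28.2 | 0.7 | 30.7 |
| south-east | 3.00 | 56.4 | 3.8 | 29.9 |
| south-east | 5.00 | 81.8 | 5.9 | 1.4 |
| south-east | 8.00 | 83.4 | 5.5 | 0.8 |
| north-east | 0.667 | 5.5 | 1.9 | 11.2 |
| north-east | 1.33 | 15.8 | 1.7 | 17.8 |
| north-east | 2.00 | 29.1 | 3.1 | 17.5 |
| north-east | 2.50 | 43.0 | 4.0 | 18.1 |
| north-east | 3.00 | 54.6 | 8.0 | 16.8 |

(scatter of a reading: 1 percentage point)

* the flask with the highest share of monomer in chains in all that became monomer in chains or side product ("all alike" if they lie within 1.5 percentage points) (noon / midnight / all alike)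
* share of monomer in chains in all that became monomer in chains or side product, noon
* share of monomer in chains in all that became monomer in chains or side product, midnight

- percentages count the free monomer that a species holds: one side product counts as two
- percentages count the whole charge, also what has not yet gone in
- a reading or a percentage of monomer in chains counts all its forms, free or not

**The oddity.** At 3.00 h, the north-east run holds less free monomer than the south-east run, 16.8% against 29.9%. Yet it holds twice the side product, 8.0% against 3.8%, with similar monomer in chains.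

**Side ratio.** I divide side product by monomer in chains and call this r, the inverse of a selectivity factor; the asked share is 1/(1+r). The readings give 0.0674 for south-east and 0.147 for north-east, so r rose while free monomer fell. These are readings, rough at a scatter of 1 percentage point. I credit warmth with the whole rise, although the agent also differs, 0.81 mM against 3.2 mM. That gives D = 12.5 K, the doubling step: the warming that doubles r.

**My reckoning.** Stepping from the nearer run, noon gets r = 0.193, a share of 83.8%. Midnight gets r = 0.0483, a share of 95.4%.

**The forecast.** It names midnight, with 88% for noon (84% to 92%) and 94% for midnight (90.5% to 96.5%), holding that “side product has the higher activation energy”. Its noon value stands above mine.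

**The flasks.** The answer is midnight: 91.2% at noon, 95.7% at midnight, a gap of 4.5 points, wider than the margin.

    free monomer + initiator → living end + monomer in chains (k = 27.0 M⁻¹ h⁻¹, Ea = 58.0 kJ mol⁻¹)
    free monomer + living end → monomer in chains + living end, rate k2*[living end]*[free monomer] (k = 210 M⁻¹ h⁻¹, Ea = 48.0 kJ mol⁻¹)
    living end + transfer agent → dead chain (kL = 660 M⁻¹ h⁻¹, Ea = 47.0 kJ mol⁻¹)
    free monomer ⇌ dormant form (K = 1.40, k = 0.0720 h⁻¹, Ea = 85.0 kJ mol⁻¹, ΔH = 5.00 kJ mol⁻¹)
    initiator + monomer in chains ⇌ idle complex (K = 27.0 M⁻¹, k = 9.10 M⁻¹ h⁻¹, Ea = 56.0 kJ mol⁻¹, ΔH = −24.0 kJ mol⁻¹)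
    free monomer + monomer in chains → side product (k = 0.970 M⁻¹ h⁻¹, Ea = 59.0 kJ mol⁻¹)
    (constants at 0 °C)

**Colder neighbour.** In the flasks r is 0.0449 at midnight, against my 0.0483, and 0.0965 at noon, below my 0.193. The same flask as midnight, run at −15 °C, takes the step D downward from south-east: r = 0.0210, a share of 97.9%. That neighbour gives 98.7%, with 0.145% side product, 10.8% monomer in chains and 88% of its free monomer still unbound.

The runs come from a simulation with constants of no real substance; the scatter is artificial.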